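**Retrosynthetic overview**
1. Target ⇒ acid removal of one tert-butyl ester and two TBS ethers ⇒ Yamaguchi ester between a silyl-protected acid (fragment A) and the primary alcohol of a bicyclic lactone (fragment B).
2. Fragment B ⇒ new carboxylate oxa-Michael/intramolecular Horner–Wadsworth–Emmons annulation of a masked cis-formyl acid with tert-butyl 2-(diethoxyphosphoryl)acrylate; the seven-membered lactone is formed last.
3. Masked formyl acid ⇒ bridged lactone from a hydrogen-atom-transfer hydrolactonisation (tertiary C–O) ⇒ organocatalytic Diels–Alder of (E)-4-methylpent-2-enal with a (Z)-2,3-disubstituted diene (cyclohexane of B, three stereocentres).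
4. Fragment A ⇒ double Stille hydroxymethylation ⇐ bromo-Wittig ⇐ ozonolysis ⇐ vinyl conjugate addition/enolate triflation of (S)-cryptone (organocatalytic Michael, then aldol ring closure).
5. Ring order: cyclohexene of A; cyclohexene of B; temporary 6-oxabicyclo[3.2.1]octane; seven-membered lactone.

Assumption: reagents and catalysts that appear only on Conditions lines (for example Comins' reagent, Bu3SnCH2OH, both amine catalysts) are bought, and the target has exactly the configuration of the given SMILES.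

**Fragment A**

Step 1
Reactants: 1 3-methylbutanal; 2 but-3-en-2-one
Product: 3 (2S)-5-oxo-2-(propan-2-yl)hexanal
Conditions: (S)-2-[methoxy(diphenyl)methyl]pyrrolidine (5 mol%), ethyl 3,4-dihydroxybenzoate (20 mol%), neat, 4 °C
Reagents that add atoms: none
Why: Enamine-catalysed asymmetric Michael addition in which the enone attacks the E-enamine of 1 on the face remote from the CPh2OMe group, setting the 2S centre that becomes the isopropyl-bearing ring carbon of fragment A.

Step 2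
Reactants: 3 (2S)-5-oxo-2-(propan-2-yl)hexanal
Product: 5 (4S)-4-(propan-2-yl)cyclohex-2-en-1-one ((S)-cryptone), via aldol ketol 4 (not isolated)
Conditions: LiOH·H2O (0.2 equiv), i-PrOH, 23 °C
Reagents that add atoms: none
Why: Intramolecular aldol condensation closes the six-membered ring of fragment A, and the mild base leaves the γ-stereocentre untouched.

Step 3
Reactants: 5 (S)-cryptone
Product: 7 (3S,4S)-3-ethenyl-4-(propan-2-yl)cyclohex-1-en-1-yl trifluoromethanesulfonate, via magnesium enolate 6 (not isolated)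
Conditions: CH2=CHMgBr (1.5 equiv), CuBr·SMe2 (10 mol%), THF, −78 °C; then Comins' reagent, −78 → 0 °C
Reagents that add atoms: vinylmagnesium bromide C=C[Mg]Br; N-(5-chloropyridin-2-yl)bis(trifluoromethanesulfonimide) (Comins' reagent) FC(F)(F)S(=O)(=O)N(c1ccc(Cl)cn1)S(=O)(=O)C(F)(F)F
Why: Copper-catalysed conjugate addition occurs anti to the C4 isopropyl group (trans-3,4, sets C3), and O-triflation of the regiodefined enolate fixes the position of the future ring double bond.

Step 4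
Reactants: 7 (3S,4S)-3-ethenyl-4-(propan-2-yl)cyclohex-1-en-1-yl trifluoromethanesulfonate
Product: 9 (3S,4S)-3-formyl-4-(propan-2-yl)cyclohex-1-en-1-yl trifluoromethanesulfonate, via ozonide 8 (not isolated)
Conditions: O3, CH2Cl2, −78 °C (Sudan Red 7B end point); then PPh3, −78 → 0 °C
Reagents that add atoms: ozone [O-][O+]=O
Why: Chemoselective ozonolysis, because the monosubstituted vinyl group reacts far faster than the electron-poor enol triflate; the β,γ-unsaturated aldehyde is used crude and cold so C3 is not epimerised.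

Step 5
Reactants: 9 (3S,4S)-3-formyl-4-(propan-2-yl)cyclohex-1-en-1-yl trifluoromethanesulfonate
Product: 10 ethyl (2Z)-2-bromo-3-[(1S,6S)-6-(propan-2-yl)-3-(trifluoromethanesulfonyloxy)cyclohex-2-en-1-yl]prop-2-enoate
Conditions: Ph3P=CHCO2Et (1.3 equiv), NBS (1.3 equiv), CH2Cl2, −20 °C; then 9, −20 → 23 °C
Reagents that add atoms: ethyl (triphenylphosphoranylidene)acetate CCOC(=O)C=P(c1ccccc1)(c1ccccc1)c1ccccc1; N-bromosuccinimide O=C1CCC(=O)N1Br
Why: Wittig olefination with the stabilised bromo ylide made in the flask runs under neutral conditions and gives the (Z)-2-bromo enoate (ester trans to the ring carbon) under thermodynamic control.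

Step 6
Reactants: 10 ethyl (2Z)-2-bromo-3-[(1S,6S)-6-(propan-2-yl)-3-(trifluoromethanesulfonyloxy)cyclohex-2-en-1-yl]prop-2-enoate
Product: 11 ethyl (2E)-2-(hydroxymethyl)-3-[(1S,6S)-3-(hydroxymethyl)-6-(propan-2-yl)cyclohex-2-en-1-yl]prop-2-enoate
Conditions: Bu3SnCH2OH (3 equiv), Pd(PPh3)4 (10 mol%), LiCl (3 equiv), 1,4-dioxane, 95 °C
Reagents that add atoms: (tributylstannyl)methanol CCCC[Sn](CCCC)(CCCC)CO
Why: Double Stille hydroxymethylation in which zerovalent palladium inserts into the alkenyl triflate and the alkenyl bromide and couples both with retention, so the (Z)-bromide becomes the (E)-2-(hydroxymethyl) enoate.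

Step 7
Reactants: 11 ethyl (2E)-2-(hydroxymethyl)-3-[(1S,6S)-3-(hydroxymethyl)-6-(propan-2-yl)cyclohex-2-en-1-yl]prop-2-enoate
Product: 12 ethyl (2E)-2-{[(tert-butyldimethylsilyl)oxy]methyl}-3-[(1S,6S)-3-{[(tert-butyldimethylsilyl)oxy]methyl}-6-(propan-2-yl)cyclohex-2-en-1-yl]prop-2-enoate
Conditions: TBSCl (2.5 equiv), imidazole, DMF, 23 °C
Reagents that add atoms: tert-butyldimethylsilyl chloride CC(C)(C)[Si](C)(C)Cl
Why: Standard silylation of both primary allylic alcohols so that only the carboxyl group is free for the later coupling.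

Step 8
Reactants: 12 bis-TBS ethyl ester
Product: 13 (2E)-2-{[(tert-butyldimethylsilyl)oxy]methyl}-3-[(1S,6S)-3-{[(tert-butyldimethylsilyl)oxy]methyl}-6-(propan-2-yl)cyclohex-2-en-1-yl]prop-2-enoic acid
Conditions: LiOH·H2O (5 equiv), THF/MeOH/H2O (3:1:1), 40 °C; then 1 M HCl to pH 4
Reagents that add atoms: lithium hydroxide [Li+].[OH-]
Why: Saponification of the only ester present; the TBS ethers and the alkene geometry survive mild hydroxide.

**Fragment B**

Step 9
Reactants: 14 tert-butyl(diphenyl)(prop-2-yn-1-yloxy)silane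
Product: 16 methyl 4-{[tert-butyl(diphenyl)silyl]oxy}but-2-ynoate, via lithium acetylide 15 (not isolated)
Conditions: n-BuLi, THF, −78 °C; then ClCO2Me, −78 → 0 °C
Reagents that add atoms: methyl chloroformate COC(=O)Cl
Why: Acylation of the lithium acetylide gives the ynoate needed for a stereodefined carbocupration.

Step 10
Reactants: 16 methyl 4-{[tert-butyl(diphenyl)silyl]oxy}but-2-ynoate
Product: 18 methyl (2Z)-3-({[tert-butyl(diphenyl)silyl]oxy}methyl)penta-2,4-dienoate, via alkenylcopper 17 (not isolated)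
Conditions: CH2=CHMgBr (2.2 equiv), CuBr·SMe2 (1.1 equiv), THF, −78 °C; then 16, −78 °C; NH4Cl (aq.), −78 °C
Reagents that add atoms: vinylmagnesium bromide C=C[Mg]Br
Why: syn-Carbocupration of the ynoate and cold protonation with retention place H cis to the new vinyl group, so the two one-carbon arms are cis as the Diels–Alder needs.

Step 11
Reactants: 18 methyl (2Z)-3-({[tert-butyl(diphenyl)silyl]oxy}methyl)penta-2,4-dienoate
Product: 19 (2Z)-3-({[tert-butyl(diphenyl)silyl]oxy}methyl)penta-2,4-dien-1-ol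
Conditions: i-Bu2AlH (2.5 equiv), CH2Cl2, −78 °C; KNaC4H4O6 (aq.)
Reagents that add atoms: none
Why: 1,2-Reduction of the conjugated ester to the allylic alcohol turns the electron-poor dienoate into an electron-rich diene.

Step 12
Reactants: 19 (2Z)-3-({[tert-butyl(diphenyl)silyl]oxy}methyl)penta-2,4-dien-1-ol
Product: 20 tert-butyl{[(2Z)-3-({[tert-butyl(diphenyl)silyl]oxy}methyl)penta-2,4-dien-1-yl]oxy}dimethylsilane
Conditions: TBSCl, imidazole, CH2Cl2, 0 → 23 °C
Reagents that add atoms: tert-butyldimethylsilyl chloride CC(C)(C)[Si](C)(C)Cl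
Why: Silylation differentiates the two oxygens (TBS on the arm that becomes the lactone carbonyl, TBDPS on the arm that becomes the ester link).

Step 13
Reactants: 20 diene; 21 (2E)-4-methylpent-2-enal
Product: 22 (1S,2S,6S)-2-{[(tert-butyldimethylsilyl)oxy]methyl}-3-({[tert-butyl(diphenyl)silyl]oxy}methyl)-6-(propan-2-yl)cyclohex-3-ene-1-carbaldehyde
Conditions: (5R)-5-benzyl-2,2,3-trimethylimidazolidin-4-one·HCl (20 mol%), MeNO2/H2O (95:5), 0 → 23 °C
Reagents that add atoms: none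
Why: Iminium-catalysed Diels–Alder reaction in which the benzyl group shields the Si face (at the α-carbon) of the (E)-iminium, the isopropyl-bearing β-carbon bonds to the unsubstituted diene terminus, and the endo transition state puts CHO cis to CH2OTBS, so C1, C2 and C6 are set with isopropyl trans to CHO.

Step 14
Reactants: 22 cyclohexene carbaldehyde
Product: 23 (1S,2S,6S)-2-{[(tert-butyldimethylsilyl)oxy]methyl}-3-({[tert-butyl(diphenyl)silyl]oxy}methyl)-6-(propan-2-yl)cyclohex-3-ene-1-carboxylic acid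
Conditions: NaClO2, NaH2PO4, 2-methylbut-2-ene, t-BuOH/H2O, 0 → 23 °C
Reagents that add atoms: sodium chlorite [Na+].[O-]Cl=O
Why: Pinnick oxidation under buffered conditions does not epimerise C1, and the scavenger protects the ring alkene from HOCl.

Step 15
Reactants: 23 cyclohexene carboxylic acid
Product: 24 (1S,2S,5R,8R)-8-{[(tert-butyldimethylsilyl)oxy]methyl}-5-({[tert-butyl(diphenyl)silyl]oxy}methyl)-2-(propan-2-yl)-6-oxabicyclo[3.2.1]octan-7-one
Conditions: Co(salen) [Co(C16H14N2O2)] (5 mol%), N-fluoro-2,4,6-trimethylpyridinium triflate (1.5 equiv), (Me2SiH)2O (1.5 equiv), PhCF3, 23 °C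
Reagents that add atoms: none
Why: Hydrogen-atom-transfer (Mukaiyama-type, radical–polar crossover) Markovnikov hydrolactonisation in which Co–H delivers H to the ring CH carbon and the tertiary centre is captured by the carboxyl group tethered on C1, which can only reach one face, so the tertiary C–O bond is set syn to the C1 carbon substituent.

Step 16
Reactants: 24 bridged lactone
Product: 25 (1S,2S,5R,8R)-8-{[(tert-butyldimethylsilyl)oxy]methyl}-5-({[tert-butyl(diphenyl)silyl]oxy}methyl)-2-(propan-2-yl)-6-oxabicyclo[3.2.1]octan-7-ol (lactol, C7 epimers)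
Conditions: i-Bu2AlH (1.2 equiv), CH2Cl2, −78 °C; KNaC4H4O6 (aq.)
Reagents that add atoms: none
Why: Partial reduction of the lactone at −78 °C stops at the lactol, bringing the C1 carbon to the aldehyde oxidation level.

Step 17
Reactants: 25 lactol
Product: 26 [(1S,2S,5R,8R)-5-({[tert-butyl(diphenyl)silyl]oxy}methyl)-7-methoxy-2-(propan-2-yl)-6-oxabicyclo[3.2.1]octan-8-yl]methanol (C7 epimers)
Conditions: CSA (10 mol%), MeOH, 0 → 23 °C
Reagents that add atoms: methanol CO
Why: Acid-catalysed acetalisation protects the lactol while the same conditions methanolyse the primary TBS ether and leave TBDPS intact; any open-chain dimethyl acetal converges at step 19.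

Step 18
Reactants: 26 acetal alcohol
Product: 28 (1S,2S,5R,8S)-5-({[tert-butyl(diphenyl)silyl]oxy}methyl)-7-methoxy-2-(propan-2-yl)-6-oxabicyclo[3.2.1]octane-8-carboxylic acid, via acetal aldehyde 27 (not isolated)
Conditions: TEMPO (10 mol%), NaOCl (5 mol%), NaClO2 (2 equiv), MeCN/phosphate buffer pH 6.7, 35 °C
Reagents that add atoms: sodium chlorite [Na+].[O-]Cl=O
Why: TEMPO/chlorite oxidation at near-neutral pH takes the primary alcohol to the acid without touching the acetal, and C8 is not epimerised because its equatorial substituent is also the stable arrangement in the bicycle.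

Step 19
Reactants: 28 acetal acid
Product: 29 (1S,2S,5R,8S)-5-({[tert-butyl(diphenyl)silyl]oxy}methyl)-7-hydroxy-2-(propan-2-yl)-6-oxabicyclo[3.2.1]octane-8-carboxylic acid (lactol, in equilibrium with the open hydroxy aldehyde)
Conditions: AcOH/THF/H2O (3:1:1), 45 °C
Reagents that add atoms: water O
Why: Mild aqueous acid hydrolysis of the methyl acetal unmasks the cis-formyl acid as its lactol while the TBDPS ether survives.

Step 20
Reactants: 30 tert-butyl 2-(diethoxyphosphoryl)acetate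
Product: 32 tert-butyl 2-(diethoxyphosphoryl)prop-2-enoate, via methoxy adduct 31 (not isolated)
Conditions: (CH2O)n, piperidine (cat.), MeOH, reflux; then TsOH (cat.), toluene, reflux, 30 min
Reagents that add atoms: formaldehyde (as paraformaldehyde) C=O
Why: Knoevenagel condensation with formaldehyde, trapped as the methanol adduct and then eliminated, gives the doubly activated acceptor.

Step 21
Reactants: 29 lactol acid; 32 tert-butyl 2-(diethoxyphosphoryl)prop-2-enoate
Product: 34 tert-butyl (5aR,6S,9R,9aS)-9-({[tert-butyl(diphenyl)silyl]oxy}methyl)-9-hydroxy-1-oxo-6-(propan-2-yl)-1,3,5a,6,7,8,9,9a-octahydro-2-benzoxepine-4-carboxylate, via phosphonate adduct 33 (not isolated)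
Conditions: 32 (1.5 equiv), LiCl (3 equiv), i-Pr2NEt (3 equiv), MeCN (5 mM), 0 → 40 °C
Reagents that add atoms: none
Why: Proposed new method: carboxylate oxa-Michael/intramolecular Horner–Wadsworth–Emmons (5+2) lactone annulation — 32 has no acidic C–H and cannot olefinate until a nucleophile adds, the only anion present is the carboxylate of 29 (the tertiary OH is not ionised by i-Pr2NEt), its reversible conjugate addition gives the lithium-chelated phosphonate carbanion 33 held next to the cis-formyl group released from the lactol, and irreversible loss of diethyl phosphate drains the uphill Michael equilibrium into the seven-membered lactone, whose ring enforces the required alkene geometry (CO2t-Bu trans to the ring carbon) and frees the tertiary alcohol; the closest known reaction type is the tandem oxa-Michael/Horner–Wadsworth–Emmons reaction of alkoxides or salicylaldehydes with 2-phosphonoacrylates, not yet shown with a carboxylate donor or for ε-lactones; no stereocentre is created and C5a/C9a are not enolised by the amine base.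

Step 22
Reactants: 34 bicyclic lactone
Product: 35 tert-butyl (5aR,6S,9R,9aS)-9-hydroxy-9-(hydroxymethyl)-1-oxo-6-(propan-2-yl)-1,3,5a,6,7,8,9,9a-octahydro-2-benzoxepine-4-carboxylate
Conditions: HF·pyridine, pyridine, THF, 0 → 23 °C
Reagents that add atoms: none
Why: Buffered fluoride cleaves the primary TBDPS ether and leaves the tert-butyl ester, the lactone and the tertiary alcohol intact; the diol is used at once.

**Union and end game**

Step 23
Reactants: 13 acid fragment A; 35 diol fragment B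
Product: 37 tert-butyl (5aR,6S,9R,9aS)-9-({[(2E)-2-{[(tert-butyldimethylsilyl)oxy]methyl}-3-[(1S,6S)-3-{[(tert-butyldimethylsilyl)oxy]methyl}-6-(propan-2-yl)cyclohex-2-en-1-yl]prop-2-enoyl]oxy}methyl)-9-hydroxy-1-oxo-6-(propan-2-yl)-1,3,5a,6,7,8,9,9a-octahydro-2-benzoxepine-4-carboxylate, via mixed anhydride 36 (not isolated)
Conditions: 13 (1.2 equiv), 2,4,6-Cl3C6H2COCl, Et3N, THF, 23 °C; then 35, DMAP, toluene, 23 °C
Reagents that add atoms: none
Why: Yamaguchi esterification in which the mixed anhydride acylates only the primary hydroxyl (the tertiary alcohol is inert), joining the fragments without touching any stereocentre.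

Step 24
Reactants: 37 protected ester
Product: 38 target, (5aR,6S,9R,9aS)-9-hydroxy-9-({[(2E)-2-(hydroxymethyl)-3-[(1S,6S)-3-(hydroxymethyl)-6-(propan-2-yl)cyclohex-2-en-1-yl]prop-2-enoyl]oxy}methyl)-1-oxo-6-(propan-2-yl)-1,3,5a,6,7,8,9,9a-octahydro-2-benzoxepine-4-carboxylic acid
Conditions: TFA/CH2Cl2/H2O (10:10:1), 0 → 23 °C
Reagents that add atoms: none
Why: Acidolysis removes the tert-butyl ester (as isobutene) and both primary TBS ethers in one operation, and no stereocentre or ester link is affected.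

**Compound list**
1 | 3-methylbutanal | CC(C)CC=O | starting material
2 | but-3-en-2-one | CC(=O)C=C | starting material
3 | (2S)-5-oxo-2-(propan-2-yl)hexanal | CC(C)[C@@H](C=O)CCC(C)=O | intermediate
4 | (4S)-3-hydroxy-4-(propan-2-yl)cyclohexan-1-one (aldol ketol, C3 epimers, not isolated) | CC(C)[C@@H]1CCC(=O)CC1O | intermediate
5 | (4S)-4-(propan-2-yl)cyclohex-2-en-1-one ((S)-cryptone) | CC(C)[C@@H]1CCC(=O)C=C1 | intermediate
6 | bromomagnesium (3S,4S)-3-ethenyl-4-(propan-2-yl)cyclohex-1-en-1-olate (not isolated) | C=C[C@@H]1C=C(O[Mg]Br)CC[C@H]1C(C)C | intermediate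
7 | (3S,4S)-3-ethenyl-4-(propan-2-yl)cyclohex-1-en-1-yl trifluoromethanesulfonate | C=C[C@@H]1C=C(OS(=O)(=O)C(F)(F)F)CC[C@H]1C(C)C | intermediate
8 | (3S,4S)-4-(propan-2-yl)-3-(1,2,4-trioxolan-3-yl)cyclohex-1-en-1-yl trifluoromethanesulfonate (ozonide, not isolated) | C1OC(OO1)[C@@H]1C=C(OS(=O)(=O)C(F)(F)F)CC[C@H]1C(C)C | intermediate
9 | (3S,4S)-3-formyl-4-(propan-2-yl)cyclohex-1-en-1-yl trifluoromethanesulfonate | O=C[C@@H]1C=C(OS(=O)(=O)C(F)(F)F)CC[C@H]1C(C)C | intermediate
10 | ethyl (2Z)-2-bromo-3-[(1S,6S)-6-(propan-2-yl)-3-(trifluoromethanesulfonyloxy)cyclohex-2-en-1-yl]prop-2-enoate | CCOC(=O)/C(Br)=C/[C@@H]1C=C(OS(=O)(=O)C(F)(F)F)CC[C@H]1C(C)C | intermediate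
11 | ethyl (2E)-2-(hydroxymethyl)-3-[(1S,6S)-3-(hydroxymethyl)-6-(propan-2-yl)cyclohex-2-en-1-yl]prop-2-enoate | CCOC(=O)/C(CO)=C/[C@@H]1C=C(CO)CC[C@H]1C(C)C | intermediate
12 | ethyl (2E)-2-{[(tert-butyldimethylsilyl)oxy]methyl}-3-[(1S,6S)-3-{[(tert-butyldimethylsilyl)oxy]methyl}-6-(propan-2-yl)cyclohex-2-en-1-yl]prop-2-enoate | CCOC(=O)/C(CO[Si](C)(C)C(C)(C)C)=C/[C@@H]1C=C(CO[Si](C)(C)C(C)(C)C)CC[C@H]1C(C)C | intermediate
13 | (2E)-2-{[(tert-butyldimethylsilyl)oxy]methyl}-3-[(1S,6S)-3-{[(tert-butyldimethylsilyl)oxy]methyl}-6-(propan-2-yl)cyclohex-2-en-1-yl]prop-2-enoic acid | OC(=O)/C(CO[Si](C)(C)C(C)(C)C)=C/[C@@H]1C=C(CO[Si](C)(C)C(C)(C)C)CC[C@H]1C(C)C | intermediate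
14 | tert-butyl(diphenyl)(prop-2-yn-1-yloxy)silane | C#CCO[Si](c1ccccc1)(c1ccccc1)C(C)(C)C | starting material
15 | lithium 3-{[tert-butyl(diphenyl)silyl]oxy}prop-1-yn-1-ide (not isolated) | [Li]C#CCO[Si](c1ccccc1)(c1ccccc1)C(C)(C)C | intermediate
16 | methyl 4-{[tert-butyl(diphenyl)silyl]oxy}but-2-ynoate | COC(=O)C#CCO[Si](c1ccccc1)(c1ccccc1)C(C)(C)C | intermediate
17 | bromomagnesium alkenyl(vinyl)cuprate, copper on C2 cis to the C3 vinyl group (not isolated) | C=C/C(CO[Si](c1ccccc1)(c1ccccc1)C(C)(C)C)=C(/C(=O)OC)[Cu-]C=C.[Mg+]Br | intermediate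
18 | methyl (2Z)-3-({[tert-butyl(diphenyl)silyl]oxy}methyl)penta-2,4-dienoate | C=C/C(CO[Si](c1ccccc1)(c1ccccc1)C(C)(C)C)=C/C(=O)OC | intermediate
19 | (2Z)-3-({[tert-butyl(diphenyl)silyl]oxy}methyl)penta-2,4-dien-1-ol | C=C/C(CO[Si](c1ccccc1)(c1ccccc1)C(C)(C)C)=C/CO | intermediate
20 | tert-butyl{[(2Z)-3-({[tert-butyl(diphenyl)silyl]oxy}methyl)penta-2,4-dien-1-yl]oxy}dimethylsilane | C=C/C(CO[Si](c1ccccc1)(c1ccccc1)C(C)(C)C)=C/CO[Si](C)(C)C(C)(C)C | intermediate
21 | (2E)-4-methylpent-2-enal | CC(C)/C=C/C=O | starting material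
22 | (1S,2S,6S)-2-{[(tert-butyldimethylsilyl)oxy]methyl}-3-({[tert-butyl(diphenyl)silyl]oxy}methyl)-6-(propan-2-yl)cyclohex-3-ene-1-carbaldehyde | CC(C)[C@@H]1CC=C(CO[Si](c2ccccc2)(c2ccccc2)C(C)(C)C)[C@@H](CO[Si](C)(C)C(C)(C)C)[C@H]1C=O | intermediate
23 | (1S,2S,6S)-2-{[(tert-butyldimethylsilyl)oxy]methyl}-3-({[tert-butyl(diphenyl)silyl]oxy}methyl)-6-(propan-2-yl)cyclohex-3-ene-1-carboxylic acid | CC(C)[C@@H]1CC=C(CO[Si](c2ccccc2)(c2ccccc2)C(C)(C)C)[C@@H](CO[Si](C)(C)C(C)(C)C)[C@H]1C(=O)O | intermediate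
24 | (1S,2S,5R,8R)-8-{[(tert-butyldimethylsilyl)oxy]methyl}-5-({[tert-butyl(diphenyl)silyl]oxy}methyl)-2-(propan-2-yl)-6-oxabicyclo[3.2.1]octan-7-one | CC(C)[C@@H]1CC[C@@]2(CO[Si](c3ccccc3)(c3ccccc3)C(C)(C)C)OC(=O)[C@@H]1[C@@H]2CO[Si](C)(C)C(C)(C)C | intermediate
25 | (1S,2S,5R,8R)-8-{[(tert-butyldimethylsilyl)oxy]methyl}-5-({[tert-butyl(diphenyl)silyl]oxy}methyl)-2-(propan-2-yl)-6-oxabicyclo[3.2.1]octan-7-ol (C7 epimers) | CC(C)[C@@H]1CC[C@@]2(CO[Si](c3ccccc3)(c3ccccc3)C(C)(C)C)OC(O)[C@@H]1[C@@H]2CO[Si](C)(C)C(C)(C)C | intermediate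
26 | [(1S,2S,5R,8R)-5-({[tert-butyl(diphenyl)silyl]oxy}methyl)-7-methoxy-2-(propan-2-yl)-6-oxabicyclo[3.2.1]octan-8-yl]methanol (C7 epimers) | CC(C)[C@@H]1CC[C@@]2(CO[Si](c3ccccc3)(c3ccccc3)C(C)(C)C)OC(OC)[C@@H]1[C@@H]2CO | intermediate
27 | (1S,2S,5R,8S)-5-({[tert-butyl(diphenyl)silyl]oxy}methyl)-7-methoxy-2-(propan-2-yl)-6-oxabicyclo[3.2.1]octane-8-carbaldehyde (not isolated) | CC(C)[C@@H]1CC[C@@]2(CO[Si](c3ccccc3)(c3ccccc3)C(C)(C)C)OC(OC)[C@@H]1[C@@H]2C=O | intermediate
28 | (1S,2S,5R,8S)-5-({[tert-butyl(diphenyl)silyl]oxy}methyl)-7-methoxy-2-(propan-2-yl)-6-oxabicyclo[3.2.1]octane-8-carboxylic acid (C7 epimers) | CC(C)[C@@H]1CC[C@@]2(CO[Si](c3ccccc3)(c3ccccc3)C(C)(C)C)OC(OC)[C@@H]1[C@@H]2C(=O)O | intermediate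
29 | (1S,2S,5R,8S)-5-({[tert-butyl(diphenyl)silyl]oxy}methyl)-7-hydroxy-2-(propan-2-yl)-6-oxabicyclo[3.2.1]octane-8-carboxylic acid (lactol, C7 epimers) | CC(C)[C@@H]1CC[C@@]2(CO[Si](c3ccccc3)(c3ccccc3)C(C)(C)C)OC(O)[C@@H]1[C@@H]2C(=O)O | intermediate
30 | tert-butyl 2-(diethoxyphosphoryl)acetate | CCOP(=O)(OCC)CC(=O)OC(C)(C)C | starting material
31 | tert-butyl 2-(diethoxyphosphoryl)-3-methoxypropanoate (not isolated) | CCOP(=O)(OCC)C(COC)C(=O)OC(C)(C)C | intermediate
32 | tert-butyl 2-(diethoxyphosphoryl)prop-2-enoate | CCOP(=O)(OCC)C(=C)C(=O)OC(C)(C)C | intermediate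
33 | 3-tert-butoxy-2-(diethoxyphosphoryl)-3-oxopropyl 2-({[tert-butyl(diphenyl)silyl]oxy}methyl)-6-formyl-2-hydroxy-5-(propan-2-yl)cyclohexane-1-carboxylate, open hydroxy aldehyde form, ring stereocentres as in 29 (not isolated) | CC(C)[C@@H]1CC[C@](O)(CO[Si](c2ccccc2)(c2ccccc2)C(C)(C)C)[C@@H](C(=O)OCC(P(=O)(OCC)OCC)C(=O)OC(C)(C)C)[C@H]1C=O | intermediate
34 | tert-butyl (5aR,6S,9R,9aS)-9-({[tert-butyl(diphenyl)silyl]oxy}methyl)-9-hydroxy-1-oxo-6-(propan-2-yl)-1,3,5a,6,7,8,9,9a-octahydro-2-benzoxepine-4-carboxylate | CC(C)[C@@H]1CC[C@](O)(CO[Si](c3ccccc3)(c3ccccc3)C(C)(C)C)[C@H]2C(=O)OCC(C(=O)OC(C)(C)C)=C[C@@H]12 | intermediate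
35 | tert-butyl (5aR,6S,9R,9aS)-9-hydroxy-9-(hydroxymethyl)-1-oxo-6-(propan-2-yl)-1,3,5a,6,7,8,9,9a-octahydro-2-benzoxepine-4-carboxylate | CC(C)[C@@H]1CC[C@](O)(CO)[C@H]2C(=O)OCC(C(=O)OC(C)(C)C)=C[C@@H]12 | intermediate
36 | mixed anhydride of 13 and 2,4,6-trichlorobenzoic acid (not isolated) | O=C(OC(=O)c1c(Cl)cc(Cl)cc1Cl)/C(CO[Si](C)(C)C(C)(C)C)=C/[C@@H]1C=C(CO[Si](C)(C)C(C)(C)C)CC[C@H]1C(C)C | intermediate
37 | tert-butyl ester, bis-TBS ether of the target (full name in step 23) | CC(C)[C@@H]1CC[C@](O)(COC(=O)/C(=C/[C@@H]2C=C(CO[Si](C)(C)C(C)(C)C)CC[C@H]2C(C)C)CO[Si](C)(C)C(C)(C)C)[C@H]2C(=O)OCC(C(=O)OC(C)(C)C)=C[C@@H]12 | intermediate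
38 | (5aR,6S,9R,9aS)-9-hydroxy-9-({[(2E)-2-(hydroxymethyl)-3-[(1S,6S)-3-(hydroxymethyl)-6-(propan-2-yl)cyclohex-2-en-1-yl]prop-2-enoyl]oxy}methyl)-1-oxo-6-(propan-2-yl)-1,3,5a,6,7,8,9,9a-octahydro-2-benzoxepine-4-carboxylic acid | CC(C)[C@@H]1CC[C@](O)(COC(=O)/C(=C/[C@@H]2C=C(CO)CC[C@H]2C(C)C)CO)[C@H]2C(=O)OCC(C(=O)O)=C[C@@H]12 | target

**Totals and risks**

Total step count: 24. Longest linear sequence: 15 steps (14 → 38 through steps 9–19 and 21–24).

Steps most likely to fail:

Step 13 (organocatalytic Diels–Alder; a β-branched enal with an acyclic trisubstituted diene may be slow or poorly regio- or enantioselective). The fallback sets out from 20 and comes back at 22, using auxiliary control instead of iminium catalysis. Commercial (E)-4-methylpent-2-enoic acid is activated with pivaloyl chloride/Et3N and added to lithiated (R)-4-benzyloxazolidin-2-one (THF, −78 °C) to give (4R)-4-benzyl-3-[(2E)-4-methylpent-2-enoyl]-1,3-oxazolidin-2-one F1. Cycloaddition of this with 20 (Et2AlCl, CH2Cl2, −78 → −30 °C; chelated s-cis imide, endo addition anti to the benzyl group) gives (4R)-4-benzyl-3-{[(1S,2S,6S)-2-{[(tert-butyldimethylsilyl)oxy]methyl}-3-({[tert-butyl(diphenyl)silyl]oxy}methyl)-6-(propan-2-yl)cyclohex-3-en-1-yl]carbonyl}-1,3-oxazolidin-2-one F2. Reductive removal of the auxiliary (LiBH4, Et2O/MeOH, 0 °C) gives [(1S,2S,6S)-2-{[(tert-butyldimethylsilyl)oxy]methyl}-3-({[tert-butyl(diphenyl)silyl]oxy}methyl)-6-(propan-2-yl)cyclohex-3-en-1-yl]methanol F3, and Dess–Martin periodinane (NaHCO3, CH2Cl2) returns 22.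

Step 15 (hydrogen-atom-transfer hydrolactonisation; it needs the conformer with axial isopropyl and carboxyl groups and passes through a tertiary centre next to CH2OSi). The fallback sets out from 23 and comes back at 24, using halonium chemistry instead. Iodolactonisation (I2, NaHCO3, MeCN, 0 °C, dark) gives (1S,2S,4S,5R,8R)-8-{[(tert-butyldimethylsilyl)oxy]methyl}-5-({[tert-butyl(diphenyl)silyl]oxy}methyl)-4-iodo-2-(propan-2-yl)-6-oxabicyclo[3.2.1]octan-7-one F4. The syn-axial iodine/isopropyl contact is a known weakness of this fallback and may force a boat six-membered ring. Radical deiodination (Bu3SnH, AIBN, toluene, 80 °C) then gives 24.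

Step 21 (the proposed annulation; the carboxylate may be too weak a Michael donor, or the aldehyde may epimerise before ring closure). The fallback uses only known reactions, sets out from 29 and comes back at 34. Wittig methylenation of the lactol (Ph3PCH3Br, KOt-Bu, 4 equiv, THF, 0 → 23 °C) gives 2-({[tert-butyl(diphenyl)silyl]oxy}methyl)-6-ethenyl-2-hydroxy-5-(propan-2-yl)cyclohexane-1-carboxylic acid (stereocentres as in 29) F5. Carboxylate alkylation with commercial tert-butyl 2-(bromomethyl)acrylate (Cs2CO3, DMF, 23 °C) gives 2-(tert-butoxycarbonyl)prop-2-en-1-yl 2-({[tert-butyl(diphenyl)silyl]oxy}methyl)-6-ethenyl-2-hydroxy-5-(propan-2-yl)cyclohexane-1-carboxylate F6. Ring-closing metathesis (second-generation Hoveyda–Grubbs catalyst, RuCl2(H2IMes)(=CH–C6H4–2-O-i-Pr), toluene, 80 °C, 2 mM) closes the seven-membered ring to 34.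

**Further compounds**
F1 | step 13 | (4R)-4-benzyl-3-[(2E)-4-methylpent-2-enoyl]-1,3-oxazolidin-2-one | CC(C)/C=C/C(=O)N1[C@H](Cc2ccccc2)COC1=O
F2 | step 13 | (4R)-4-benzyl-3-{[(1S,2S,6S)-2-{[(tert-butyldimethylsilyl)oxy]methyl}-3-({[tert-butyl(diphenyl)silyl]oxy}methyl)-6-(propan-2-yl)cyclohex-3-en-1-yl]carbonyl}-1,3-oxazolidin-2-one | CC(C)[C@@H]1CC=C(CO[Si](c2ccccc2)(c2ccccc2)C(C)(C)C)[C@@H](CO[Si](C)(C)C(C)(C)C)[C@H]1C(=O)N1[C@H](Cc2ccccc2)COC1=O
F3 | step 13 | [(1S,2S,6S)-2-{[(tert-butyldimethylsilyl)oxy]methyl}-3-({[tert-butyl(diphenyl)silyl]oxy}methyl)-6-(propan-2-yl)cyclohex-3-en-1-yl]methanol | CC(C)[C@@H]1CC=C(CO[Si](c2ccccc2)(c2ccccc2)C(C)(C)C)[C@@H](CO[Si](C)(C)C(C)(C)C)[C@H]1CO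
F4 | step 15 | (1S,2S,4S,5R,8R)-8-{[(tert-butyldimethylsilyl)oxy]methyl}-5-({[tert-butyl(diphenyl)silyl]oxy}methyl)-4-iodo-2-(propan-2-yl)-6-oxabicyclo[3.2.1]octan-7-one | CC(C)[C@@H]1C[C@H](I)[C@@]2(CO[Si](c3ccccc3)(c3ccccc3)C(C)(C)C)OC(=O)[C@@H]1[C@@H]2CO[Si](C)(C)C(C)(C)C
F5 | step 21 | 2-({[tert-butyl(diphenyl)silyl]oxy}methyl)-6-ethenyl-2-hydroxy-5-(propan-2-yl)cyclohexane-1-carboxylic acid (stereocentres as in 29) | CC(C)[C@@H]1CC[C@](O)(CO[Si](c2ccccc2)(c2ccccc2)C(C)(C)C)[C@@H](C(=O)O)[C@H]1C=C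
F6 | step 21 | 2-(tert-butoxycarbonyl)prop-2-en-1-yl 2-({[tert-butyl(diphenyl)silyl]oxy}methyl)-6-ethenyl-2-hydroxy-5-(propan-2-yl)cyclohexane-1-carboxylate (stereocentres as in 29) | CC(C)[C@@H]1CC[C@](O)(CO[Si](c2ccccc2)(c2ccccc2)C(C)(C)C)[C@@H](C(=O)OCC(=C)C(=O)OC(C)(C)C)[C@H]1C=C
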